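The route rests on opening the O1–C2 bond of the flavan-4-ol pyran ring (O1, C2, C3, C4, C4a, C8a) of the aromatic half, which leaves a 2'-hydroxychalcone. Because the second ortho oxygen (on C5) is already locked in the benzofuran ketal, only one phenol can cyclise. A chalcone isomerase closes this last ring and sets C2 (S); a ketoreductase in the same pot sets C4 (R). The precursor is a tetracyclic ketal bearing one free phenol next to an (E)-cinnamoyl group, made by Pummerer-ketone-type oxidative cross-coupling of an (S)-flavan-4-ol phenol with 2',6'-dihydroxy-3',4'-dimethoxychalcone.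

Key step: step 8

Assumption: a chalcone isomerase and an (R)-selective ketoreductase that accept the bulky chalcone 14 are taken to be obtainable by panel screening or a few rounds of evolution, and acetophenones 1 and 8 are treated as catalogue compounds.

Step 1
Reactants: 1 2'-hydroxy-3',4',6'-trimethoxyacetophenone
Product: 3 5,7,8-trimethoxychromone, via enaminone 2 (not isolated)
Conditions: Me2NCH(OMe)2 (2 equiv), toluene, 100 °C; then conc. HCl, CH2Cl2, rt
Reagents that add atoms: N,N-dimethylformamide dimethyl acetal, COC(OC)N(C)C
Why: Condensation of the methyl ketone with the amide acetal gives the enaminone, which cyclises under acid with loss of dimethylamine (standard enaminone chromone synthesis); no stereocentre is formed.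

Step 2
Reactants: 3 5,7,8-trimethoxychromone; 4 phenylboronic acid
Product: 5 (S)-5,7,8-trimethoxyflavanone
Conditions: Pd(OCOCF3)2 (5 mol %), (R)-t-BuPyOx (6 mol %), NH4PF6 (30 mol %), H2O (5 equiv), ClCH2CH2Cl, 60 °C
Reagents that add atoms: none
Why: Pd(II)/pyridine-oxazoline-catalysed asymmetric conjugate addition of an arylboronic acid to a chromone (Hayashi–Miyaura-type 1,4-addition, Pd enolate protonated by water); the ligand controls C2, and by analogy with cyclic enones the (R)-ligand should deliver the 2S flavanone.

Step 3
Reactants: 5 (S)-5,7,8-trimethoxyflavanone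
Product: 6 (S)-5-hydroxy-7,8-dimethoxyflavanone
Conditions: BCl3 (1.5 equiv), CH2Cl2, −78 → 0 °C; aq. NaHCO3
Reagents that add atoms: none
Why: Chelation-controlled Lewis-acid ether cleavage: boron bridges the C4 carbonyl and the peri 5-methoxy oxygen, so only this methyl ether should be cleaved, and the low temperature should leave C2 untouched.

Step 4
Reactants: 6 (S)-5-hydroxy-7,8-dimethoxyflavanone
Product: 7 (2S,4S)-5-hydroxy-7,8-dimethoxyflavan-4-ol
Conditions: NaBH4, MeOH–THF, 0 °C; aq. NH4Cl (no acid)
Reagents that add atoms: none
Why: Borohydride 1,2-reduction with axial hydride delivery should give mainly the 2,4-cis alcohol; the C4 configuration is irrelevant because this hydroxyl is expelled in step 7.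

Step 5
Reactants: 8 6'-hydroxy-2',3',4'-trimethoxyacetophenone; 9 benzaldehyde
Product: 10 (E)-6'-hydroxy-2',3',4'-trimethoxychalcone
Conditions: KOH (50 % aq.), EtOH, 0 °C → rt; cold 1 M HCl to pH 5
Reagents that add atoms: none
Why: Claisen–Schmidt condensation of the ketone enolate with non-enolisable benzaldehyde followed by E1cB dehydration should give the (E)-enone, which stays open as its phenoxide in strong base.

Step 6
Reactants: 10 (E)-6'-hydroxy-2',3',4'-trimethoxychalcone
Product: 11 (E)-2',6'-dihydroxy-3',4'-dimethoxychalcone
Conditions: BCl3 (3 equiv), CH2Cl2, −40 → 0 °C; ice/aq. NaHCO3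
Reagents that add atoms: none
Why: Chelation-assisted BCl3 demethylation should cleave the crowded 2'-methyl ether ortho to the carbonyl and spare the 3'- and 4'-methyl ethers; cold, brief work-up should keep the 2',6'-dihydroxychalcone open.

Step 7
Reactants: 7 (2S,4S)-5-hydroxy-7,8-dimethoxyflavan-4-ol; 11 (E)-2',6'-dihydroxy-3',4'-dimethoxychalcone
Product: 14 ketal chalcone, via aryl dienone 12 (not isolated), via enol ketal 13 (not isolated)
Conditions: 7 added slowly to PhI(OAc)2 (1.05 equiv) and 11 (3 equiv), (CF3)2CHOH–CH2Cl2 1:3, −40 → 0 °C; aq. NaHCO3
Reagents that add atoms: none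
Why: Pummerer's-ketone/usnic-acid-type oxidative phenol cross-coupling in which PhI(OAc)2 converts the non-chelated p-methoxyphenol 7 (slow addition keeps it from acting as its own nucleophile, and the chelated phenols of 11 are oxidised more slowly) into a phenoxonium ion whose C4a is blocked and whose C6 is the electron-rich α-carbon of a vinylogous ester, so that the only free ring carbon of 11 (C5') should add to the methoxy-bearing para carbon C8 to give 12, after which the neighbouring 6'-hydroxyl closes the dihydrofuran by 5-exo oxa-Michael addition to C8a along the axial, anomerically favoured trajectory trans to the equatorial C2 phenyl (the cis ring fusion ties C8 to C8a, and reversible ionisation of the C8 methyl ether of 12 should let both C8 epimers drain through this closure), and enol 13 expels the C4 hydroxyl as water to give the conjugated enone of 14.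

Step 8
Reactants: 14 ketal chalcone
Product: 16 6''-demethoxyneocalycopterone (target), via flavanone 15 (not isolated)
Conditions: chalcone isomerase, KPi buffer pH 7.0, DMSO (10 % v/v), 30 °C; then (R)-selective ketoreductase, NADP+ (cat.), i-PrOH (10 % v/v), 30 °C
Reagents that add atoms: none
Why: A chalcone isomerase binds the 2'-phenolate of 14 and catalyses intramolecular conjugate (oxa-Michael) addition of the only free phenol oxygen to the enone β-carbon through an enzyme-stabilised enolate, giving (2S)-flavanone 15, which an NADPH-dependent ketoreductase of the flavanone 4-reductase type reduces in the same pot. The closest known reactions are the chalcone to (2S)-flavanone isomerisation and the flavanone to (2S,4R)-flavan-4-ol reduction of flavonoid biosynthesis. The pyran ring closes in the 6-endo-trig mode by O1–C2 bond formation. C2 (S) is set by the isomerase active site, which exposes a single enone face irrespective of the remote ketal stereocentres, and C4 (R, trans to the phenyl) by anti-Prelog hydride transfer inside the reductase pocket, against the cis preference of small hydride reagents. The step needs site selectivity between the two ortho oxygens, secured because the second is locked in the benzofuran ketal, and chemoselectivity for the aryl ketone over the hindered cross-conjugated vinylogous-ester carbonyl of the core, which the shape-selective reductase should provide. Reduction directly after closure should also prevent C2 epimerisation of 15 by retro-oxa-Michael opening, and the near-neutral pH keeps the uncatalysed closure slow.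

Compound list
1 | 2'-hydroxy-3',4',6'-trimethoxyacetophenone | CC(=O)c1c(OC)cc(OC)c(OC)c1O | starting material
2 | (E)-3-(dimethylamino)-1-(2-hydroxy-3,4,6-trimethoxyphenyl)prop-2-en-1-one (enaminone) | CN(C)/C=C/C(=O)c1c(OC)cc(OC)c(OC)c1O | intermediate (not isolated)
3 | 5,7,8-trimethoxychromone (5,7,8-trimethoxy-4H-chromen-4-one) | COc1cc(OC)c(OC)c2OC=CC(=O)c12 | intermediate
4 | phenylboronic acid | OB(O)c1ccccc1 | starting material
5 | (S)-5,7,8-trimethoxyflavanone | COc1cc(OC)c(OC)c2O[C@H](c3ccccc3)CC(=O)c12 | intermediate
6 | (S)-5-hydroxy-7,8-dimethoxyflavanone | COc1cc(O)c2c(c1OC)O[C@H](c1ccccc1)CC2=O | intermediate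
7 | (2S,4S)-5-hydroxy-7,8-dimethoxyflavan-4-ol (2,4-cis) | COc1cc(O)c2c(c1OC)O[C@H](c1ccccc1)C[C@@H]2O | intermediate
8 | 6'-hydroxy-2',3',4'-trimethoxyacetophenone | COc1cc(O)c(C(C)=O)c(OC)c1OC | starting material
9 | benzaldehyde | O=Cc1ccccc1 | starting material
10 | (E)-6'-hydroxy-2',3',4'-trimethoxychalcone | COc1cc(O)c(C(=O)/C=C/c2ccccc2)c(OC)c1OC | intermediate
11 | (E)-2',6'-dihydroxy-3',4'-dimethoxychalcone | COc1cc(O)c(C(=O)/C=C/c2ccccc2)c(O)c1OC | intermediate
12 | aryl dienone: (2S,4S)-4-hydroxy-7,8-dimethoxy-2-phenyl-2,3,4,8-tetrahydro-5H-chromen-5-one carrying at C8, on the face opposite to the C2 phenyl, a 3-[(E)-cinnamoyl]-2,4-dihydroxy-5,6-dimethoxyphenyl group | COC1=CC(=O)C2=C(O[C@H](c3ccccc3)C[C@@H]2O)[C@]1(OC)c1c(O)c(C(=O)/C=C/c2ccccc2)c(O)c(OC)c1OC | intermediate (not isolated)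
13 | enol ketal: 12 after addition of the aryl 2-hydroxyl to C8a (cis-fused dihydrobenzofuran, aryloxy oxygen trans to the C2 phenyl, C5 enol, C4 hydroxyl retained) | COC1=CC(O)=C2[C@@H](O)C[C@@H](c3ccccc3)O[C@]23Oc2c(C(=O)/C=C/c4ccccc4)c(O)c(OC)c(OC)c2[C@]13OC | intermediate (not isolated)
14 | ketal chalcone: (2S,8S,8aS)-7,8-dimethoxy-2-phenyl-2,3,8,8a-tetrahydro-5H-chromen-5-one whose C8 (C–C bond) and C8a (C–O bond) are bridged by a benzene ring that carries, going round from the ketal oxygen, an (E)-cinnamoyl group, a free hydroxyl and two methoxy groups | COC1=CC(=O)C2=CC[C@@H](c3ccccc3)O[C@]23Oc2c(C(=O)/C=C/c4ccccc4)c(O)c(OC)c(OC)c2[C@]13OC | intermediate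
15 | (2S)-flavanone of 14 (chroman-4-one ring closed between the free phenol oxygen and the cinnamoyl β-carbon) | COC1=CC(=O)C2=CC[C@@H](c3ccccc3)O[C@]23Oc2c4c(c(OC)c(OC)c2[C@]13OC)O[C@H](c1ccccc1)CC4=O | intermediate (not isolated)
16 | 6''-demethoxyneocalycopterone, the (2S,4R)-flavan-4-ol from 15, with the (2''S,8''S,8a''S) ketal half | COC1=CC(=O)C2=CC[C@@H](c3ccccc3)O[C@]23Oc2c4c(c(OC)c(OC)c2[C@]13OC)O[C@H](c1ccccc1)C[C@H]4O | target

Total step count: 8. Longest linear sequence: 6 steps (steps 1, 2, 3, 4, 7, 8).

Steps most likely to fail

Step 7. The process at risk is the cross-coupling itself. The phenoxonium ion may be captured by a second molecule of 7 instead of 11, the oxidant may attack 11, the arene may add at the ortho carbon C6 with re-aromatisation, or facial control relative to the remote C2 phenyl may be weak. The fallback separates oxidation from coupling; it sets out from 7 and returns at 14. Compound 7 alone is oxidised with PhI(OAc)2 in MeOH over NaHCO3 at 0 °C to the isolable quinone monoketal F1, which no longer has a nucleophilic arene and never meets the oxidant together with 11. F1 and 11 are then combined with a Brønsted acid (acid clay or catalytic TfOH) in (CF3)2CHOH–CH2Cl2 at −20 °C (acid-promoted quinone-monoketal/phenol coupling). Ionisation of the ketal gives the same C8 oxocarbenium ion, and arylation, oxa-Michael closure and loss of water should lead to 14.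

Step 8. The process at risk is enzyme turnover: the pentasubstituted, ketal-fused A-ring may not fit the isomerase pocket, so slow uncatalysed closure erodes C2 control, or the reductase may attack the wrong carbonyl. The fallback gives up enzymatic control; it sets out from 14, returns at 15 and ends at 16. NaOAc in EtOH at 50 °C closes the ring under thermodynamic control to give 15 together with its C2 epimer, the (2R)-flavanone F2. The two are separated by chromatography, and F2 is returned to the same conditions, where retro-oxa-Michael opening and re-closure regenerate the mixture. Isolated 15 is then reduced under reagent control by Corey–Bakshi–Shibata reduction ((S)-Me-CBS, catecholborane, toluene, −40 °C), which should place the hydroxyl 4R with the aryl ring as the large group.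

Step 6. The process at risk is Lewis-acid-promoted closure of the 2',6'-dihydroxychalcone to flavanones through either phenol, or cleavage of a second methyl ether. The fallback moves the demethylation ahead of the condensation and protects both phenols; it sets out from 8 and returns at 11. BCl3 in CH2Cl2 converts 8 into 2',6'-dihydroxy-3',4'-dimethoxyacetophenone F3. NaH and MOMCl in DMF give its bis(methoxymethyl) ether F4. Claisen–Schmidt condensation with 9 (KOH, EtOH) gives the bis-MOM chalcone F5. Brief treatment with 3 M HCl in MeOH at rt removes both acetals and should release 11 without cyclisation.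

Further compounds
F1 | step 7 | (2S,4S)-4-hydroxy-7,8,8-trimethoxy-2-phenyl-2,3,4,8-tetrahydro-5H-chromen-5-one (quinone monoketal of 7) | COC1=CC(=O)C2=C(O[C@H](c3ccccc3)C[C@@H]2O)C1(OC)OC
F2 | step 8 | (2R)-flavanone, C2 epimer of 15 | COC1=CC(=O)C2=CC[C@@H](c3ccccc3)O[C@]23Oc2c4c(c(OC)c(OC)c2[C@]13OC)O[C@@H](c1ccccc1)CC4=O
F3 | step 6 | 2',6'-dihydroxy-3',4'-dimethoxyacetophenone | COc1cc(O)c(C(C)=O)c(O)c1OC
F4 | step 6 | 3',4'-dimethoxy-2',6'-bis(methoxymethoxy)acetophenone | COCOc1cc(OC)c(OC)c(OCOC)c1C(C)=O
F5 | step 6 | (E)-3',4'-dimethoxy-2',6'-bis(methoxymethoxy)chalcone | COCOc1cc(OC)c(OC)c(OCOC)c1C(=O)/C=C/c1ccccc1
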